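## Retrosynthetic overview

1. Target ⇒ remove the C8 methacrylate and the 11,13-epoxide (last ring, from the exocyclic methylene by hydroxyl-directed epoxidation) ⇒ 8,9-diol α-methylene lactone.
2. ⇒ C6–C7: an intramolecular CrCl2 Barbier allylation with lactonisation closes the ten-membered carbocycle and the γ-lactone together (second ring-forming event).
3. ⇒ C7–C11: Morita–Baylis–Hillman reaction and allylic bromination on a dialdehyde that already carries the 3(2H)-furanone.
4. ⇒ furanone (first ring) by PtCl2-catalysed heterocyclisation with 1,2-shift of C9 from C1 to C10 in an acyclic 2-hydroxy-2-alkynyl methyl ketone; the C1 carbinol configuration is relayed to quaternary C10.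
5. ⇒ that ketol from L-threono-1,4-lactone (C7, C8, C9, C1), ethyl vinyl ether (C10, C14) and (2Z)-3-methylpent-2-en-4-yn-1-ol (C2–C6, C15); methyl acrylate gives C11–C13.

Assumption: L-threono-1,4-lactone and (2Z)-3-methylpent-2-en-4-yn-1-ol are bought as catalogue compounds. Atom labels C1–C15 follow germacrane numbering; TBS = tert-butyldimethylsilyl, TES = triethylsilyl.

## Route

Step 1
Reactants: 1 (2Z)-3-methylpent-2-en-4-yn-1-ol
Product: 2 triethyl{[(2Z)-3-methylpent-2-en-4-yn-1-yl]oxy}silane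
Conditions: TESCl, imidazole, CH2Cl2, 0 °C
Reagents that add atoms: chlorotriethylsilane (TESCl), CC[Si](Cl)(CC)CC
Why: Imidazole-mediated silyl ether formation masks the allylic OH, so the Z-enynol cannot cyclise to a furan under later metal catalysis and the terminal alkyne can be lithiated; no stereocentre is involved.

Step 2
Reactants: 3 L-threono-1,4-lactone [(3R,4S)-3,4-dihydroxyoxolan-2-one]
Product: 4 (3R,4S)-3,4-bis(TBS-oxy)oxolan-2-one
Conditions: TBSOTf, 2,6-lutidine, CH2Cl2, 0 °C → rt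
Reagents that add atoms: tert-butyldimethylsilyl trifluoromethanesulfonate (TBSOTf), CC(C)(C)[Si](C)(C)OS(=O)(=O)C(F)(F)F
Why: Silylation of both secondary hydroxyls with the silyl triflate gives bulky, non-chelating ethers needed for Felkin–Anh control in step 3; the two chiral-pool centres (later C9 and C8) are untouched.

Step 3
Reactants: 4 (3R,4S)-3,4-bis(TBS-oxy)oxolan-2-one; 5 ethyl vinyl ether; 2 triethyl{[(2Z)-3-methylpent-2-en-4-yn-1-yl]oxy}silane
Product: 11 (3S,4R,5S)-4,5-bis(TBS-oxy)-3-hydroxy-3-[(3Z)-3-methyl-5-(TES-oxy)pent-3-en-1-yn-1-yl]-6-(TES-oxy)hexan-2-one, via 1-ethoxyvinyllithium 6 (not isolated), via lithium lactolate 7 (not isolated), via lithium acetylide 8 (not isolated), via dilithium dialkoxide 9 (not isolated), via enol ether carbinol 10 (not isolated)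
Conditions: 5, t-BuLi, THF, −78 → 0 °C; 4, −78 °C; then 2/n-BuLi (THF, −78 °C), −78 → −20 °C; TESCl, −78 °C; H2O; PPTS (cat.), THF–H2O, 0 °C
Reagents that add atoms: chlorotriethylsilane (TESCl), CC[Si](Cl)(CC)CC; water, O
Why: One-pot sequential double addition to a lactone (acyl-anion equivalent 6, then acetylide 8 on the ring-opened ketone): polar Felkin–Anh attack anti to the C9–OTBS bond sets the carbinol C1 (3S in 11), the primary alkoxide alone is silylated, and mild enol-ether hydrolysis unveils the acetyl group.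

Step 4
Reactants: 11 (3S,4R,5S)-4,5-bis(TBS-oxy)-3-hydroxy-3-[(3Z)-3-methyl-5-(TES-oxy)pent-3-en-1-yn-1-yl]-6-(TES-oxy)hexan-2-one
Product: 12 (2S)-2-[(1R,2S)-1,2-bis(TBS-oxy)-3-(TES-oxy)propyl]-2-methyl-5-[(2Z)-4-(TES-oxy)but-2-en-2-yl]furan-3(2H)-one
Conditions: PtCl2 (10 mol%), toluene, 80 °C
Reagents that add atoms: none
Why: Platinum-catalysed heterocyclisation/1,2-migration cascade of a 2-hydroxy-2-alkynyl ketone (α-ketol-type 1,2-shift, stepwise and cationic): the acetyl oxygen adds 5-endo to the PtCl2-bound alkyne, then C9 shifts suprafacially with retention from C1 to the oxocarbenium carbon, so the C1 configuration becomes that of quaternary C10 (S) and C1 becomes the ring ketone.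

Step 5
Reactants: 12 (2S)-2-[(1R,2S)-1,2-bis(TBS-oxy)-3-(TES-oxy)propyl]-2-methyl-5-[(2Z)-4-(TES-oxy)but-2-en-2-yl]furan-3(2H)-one
Product: 13 (2R,3R)-2,3-bis(TBS-oxy)-3-{(2S)-2-methyl-3-oxo-5-[(2Z)-4-oxobut-2-en-2-yl]-2,3-dihydrofuran-2-yl}propanal
Conditions: (COCl)2, DMSO, CH2Cl2, −78 → −35 °C; Et3N, → 0 °C
Reagents that add atoms: none
Why: Swern oxidation, in which primary triethylsilyl ethers are cleaved by the chlorosulfonium reagent and oxidised directly to aldehydes while the secondary TBS ethers survive; the Z-enal geometry and the α-silyloxy centre are retained at low temperature.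

Step 6
Reactants: 13 (2R,3R)-2,3-bis(TBS-oxy)-3-{(2S)-2-methyl-3-oxo-5-[(2Z)-4-oxobut-2-en-2-yl]-2,3-dihydrofuran-2-yl}propanal; 14 methyl acrylate
Product: 15 methyl (4S,5R)-4,5-bis(TBS-oxy)-3-hydroxy-2-methylidene-5-{(2S)-2-methyl-3-oxo-5-[(2Z)-4-oxobut-2-en-2-yl]-2,3-dihydrofuran-2-yl}pentanoate (C3 epimers)
Conditions: DABCO, 14 (excess), 1,4-dioxane–H2O (1:1), rt
Reagents that add atoms: none
Why: Morita–Baylis–Hillman reaction, chemoselective for the saturated α-silyloxy aldehyde (C7) because the β,β-disubstituted Z-enal (C6) is not an acceptor under these conditions; the new carbinol centre is erased in step 7.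

Step 7
Reactants: 15 methyl (4S,5R)-4,5-bis(TBS-oxy)-3-hydroxy-2-methylidene-5-{(2S)-2-methyl-3-oxo-5-[(2Z)-4-oxobut-2-en-2-yl]-2,3-dihydrofuran-2-yl}pentanoate
Product: 16 methyl (2Z,4S,5R)-2-(bromomethyl)-4,5-bis(TBS-oxy)-5-{(2S)-2-methyl-3-oxo-5-[(2Z)-4-oxobut-2-en-2-yl]-2,3-dihydrofuran-2-yl}pent-2-enoate
Conditions: NBS/Me2S (premixed), CH2Cl2, −20 °C → rt
Reagents that add atoms: N-bromosuccinimide (NBS), BrN1C(=O)CCC1=O
Why: Corey–Kim-type activation of the Baylis–Hillman alcohol and SN2′ delivery of bromide give the thermodynamically preferred (Z)-2-(bromomethyl)enoate; premixing NBS with Me2S avoids free electrophilic bromine at the furanone.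

Step 8
Reactants: 16 methyl (2Z,4S,5R)-2-(bromomethyl)-4,5-bis(TBS-oxy)-5-{(2S)-2-methyl-3-oxo-5-[(2Z)-4-oxobut-2-en-2-yl]-2,3-dihydrofuran-2-yl}pent-2-enoate
Product: 18 (4Z,6R,7S,8S,9R,10S)-8,9-bis(TBS-oxy)-3,10-epoxy-1-oxogermacra-2,4,11(13)-trien-12,6-olide, via seco hydroxy ester 17 (not isolated)
Conditions: CrCl2 (8 equiv), DMF–THF, rt, slow addition (2 mM); aq. work-up; PPTS (cat.), CH2Cl2, rt
Reagents that add atoms: none
Why: Intramolecular chromium Barbier (Nozaki–Hiyama–Kishi-type) 2-(alkoxycarbonyl)allylation with lactonisation forms C6–C7, the ten-membered carbocycle and the lactone; C6 (R) and C7 (S) are predicted from a chair with C5 and C8 equatorial (6,7-anti, trans-lactone), the tethered aldehyde reaching the allyl face that carries the C9 tether with the C8–O bond in the allyl plane.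

Step 9
Reactants: 18 (4Z,6R,7S,8S,9R,10S)-8,9-bis(TBS-oxy)-3,10-epoxy-1-oxogermacra-2,4,11(13)-trien-12,6-olide
Product: 19 (4Z,6R,7R,8S,9R,10S)-3,10-epoxy-8,9-dihydroxy-1-oxogermacra-2,4,11(13)-trien-12,6-olide
Conditions: 48% aq. HF, MeCN, 0 °C → rt
Reagents that add atoms: none
Why: Acidic fluoride desilylation removes both TBS ethers without touching the lactone, the furanone or the exocyclic alkene; no stereocentre changes (the C7 descriptor changes only through CIP priorities).

Step 10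
Reactants: 19 (4Z,6R,7R,8S,9R,10S)-3,10-epoxy-8,9-dihydroxy-1-oxogermacra-2,4,11(13)-trien-12,6-olide
Product: 21 (4Z,6R,7R,8S,9R,10S,11S)-3,10:11,13-diepoxy-8,9-dihydroxy-1-oxogermacra-2,4-dien-12,6-olide, via magnesium diolate 20 (not isolated)
Conditions: Bu2Mg (1.0 equiv), THF–toluene, −40 °C; TBHP (in decane), −40 → 0 °C
Reagents that add atoms: tert-butyl hydroperoxide (TBHP), CC(C)(C)OO
Why: Proposed new method: substrate-templated, magnesium-alkoxide-directed nucleophilic (Weitz–Scheffer) epoxidation, in which Bu2Mg turns the C8/C9 diol into a magnesium diolate that binds TBHP as Mg–OOtBu, the peroxide is delivered conjugately to C13 from the metal anchored at O8, and the enolate closes on the proximal peroxide oxygen while the leaving tert-butoxide stays on that magnesium, so oxygen is attached to C11 on the face syn to C8 (11S), against the intrinsic steric bias; only the strained s-cis exocyclic enoate is electrophilic enough to react; the closest known reaction types are the Bu2Mg/dialkyl tartrate/TBHP epoxidation of enones (a magnesium diolate carries the peroxide) and the hydroxyl-directed syn epoxidation of γ-hydroxy enoates and vinyl sulfones with LiOOtBu.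

Step 11
Reactants: 21 (4Z,6R,7R,8S,9R,10S,11S)-3,10:11,13-diepoxy-8,9-dihydroxy-1-oxogermacra-2,4-dien-12,6-olide; 22 methacryloyl chloride
Product: 23 (4Z,6R,7S,8S,9R,10S,11S)-3,10:11,13-diepoxy-9-hydroxy-8-(2-methylprop-2-enoyloxy)-1-oxogermacra-2,4-dien-12,6-olide (target)
Conditions: Et3N, DMAP (cat.), CH2Cl2, −40 → −10 °C
Reagents that add atoms: none
Why: DMAP-catalysed acylation with the acid chloride takes place at the C8 hydroxyl because the C9 hydroxyl is neopentylic (next to quaternary C10) and hydrogen-bonded to the furanone; no stereocentre is affected.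

## Compound list

1 | (2Z)-3-methylpent-2-en-4-yn-1-ol | C#C/C(C)=C\CO | starting material
2 | triethyl{[(2Z)-3-methylpent-2-en-4-yn-1-yl]oxy}silane | C#C/C(C)=C\CO[Si](CC)(CC)CC | intermediate
3 | L-threono-1,4-lactone, (3R,4S)-3,4-dihydroxyoxolan-2-one | O=C1[C@H](O)[C@@H](O)CO1 | starting material
4 | (3R,4S)-3,4-bis[(tert-butyldimethylsilyl)oxy]oxolan-2-one | O=C1[C@H](O[Si](C)(C)C(C)(C)C)[C@@H](O[Si](C)(C)C(C)(C)C)CO1 | intermediate
5 | ethyl vinyl ether (ethoxyethene) | C=COCC | starting material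
6 | 1-ethoxyvinyllithium | [Li]C(=C)OCC | intermediate
7 | lithium (3R,4S)-3,4-bis[(tert-butyldimethylsilyl)oxy]-2-(1-ethoxyethenyl)oxolan-2-olate (C2 epimers) | [Li]OC1(C(=C)OCC)[C@H](O[Si](C)(C)C(C)(C)C)[C@@H](O[Si](C)(C)C(C)(C)C)CO1 | intermediate
8 | [(3Z)-3-methyl-5-(triethylsilyloxy)pent-3-en-1-yn-1-yl]lithium | [Li]C#C/C(C)=C\CO[Si](CC)(CC)CC | intermediate
9 | dilithium (3S,4R,5S)-4,5-bis[(tert-butyldimethylsilyl)oxy]-2-ethoxy-3-[(3Z)-3-methyl-5-(triethylsilyloxy)pent-3-en-1-yn-1-yl]hex-1-ene-3,6-diolate | C=C(OCC)[C@](O[Li])(C#C/C(C)=C\CO[Si](CC)(CC)CC)[C@H](O[Si](C)(C)C(C)(C)C)[C@@H](O[Si](C)(C)C(C)(C)C)CO[Li] | intermediate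
10 | (3S,4R,5S)-4,5-bis[(tert-butyldimethylsilyl)oxy]-2-ethoxy-3-[(3Z)-3-methyl-5-(triethylsilyloxy)pent-3-en-1-yn-1-yl]-6-(triethylsilyloxy)hex-1-en-3-ol | C=C(OCC)[C@](O)(C#C/C(C)=C\CO[Si](CC)(CC)CC)[C@H](O[Si](C)(C)C(C)(C)C)[C@@H](O[Si](C)(C)C(C)(C)C)CO[Si](CC)(CC)CC | intermediate
11 | (3S,4R,5S)-4,5-bis[(tert-butyldimethylsilyl)oxy]-3-hydroxy-3-[(3Z)-3-methyl-5-(triethylsilyloxy)pent-3-en-1-yn-1-yl]-6-(triethylsilyloxy)hexan-2-one | CC(=O)[C@](O)(C#C/C(C)=C\CO[Si](CC)(CC)CC)[C@H](O[Si](C)(C)C(C)(C)C)[C@@H](O[Si](C)(C)C(C)(C)C)CO[Si](CC)(CC)CC | intermediate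
12 | (2S)-2-{(1R,2S)-1,2-bis[(tert-butyldimethylsilyl)oxy]-3-(triethylsilyloxy)propyl}-2-methyl-5-[(2Z)-4-(triethylsilyloxy)but-2-en-2-yl]furan-3(2H)-one | CC[Si](CC)(CC)OC/C=C(/C)C1=CC(=O)[C@@](C)(O1)[C@H](O[Si](C)(C)C(C)(C)C)[C@@H](O[Si](C)(C)C(C)(C)C)CO[Si](CC)(CC)CC | intermediate
13 | (2R,3R)-2,3-bis[(tert-butyldimethylsilyl)oxy]-3-{(2S)-2-methyl-3-oxo-5-[(2Z)-4-oxobut-2-en-2-yl]-2,3-dihydrofuran-2-yl}propanal | O=C/C=C(/C)C1=CC(=O)[C@@](C)(O1)[C@H](O[Si](C)(C)C(C)(C)C)[C@@H](O[Si](C)(C)C(C)(C)C)C=O | intermediate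
14 | methyl acrylate (methyl prop-2-enoate) | C=CC(=O)OC | starting material
15 | methyl (4S,5R)-4,5-bis[(tert-butyldimethylsilyl)oxy]-3-hydroxy-2-methylidene-5-{(2S)-2-methyl-3-oxo-5-[(2Z)-4-oxobut-2-en-2-yl]-2,3-dihydrofuran-2-yl}pentanoate (C3 epimers) | O=C/C=C(/C)C1=CC(=O)[C@@](C)(O1)[C@H](O[Si](C)(C)C(C)(C)C)[C@@H](O[Si](C)(C)C(C)(C)C)C(O)C(=C)C(=O)OC | intermediate
16 | methyl (2Z,4S,5R)-2-(bromomethyl)-4,5-bis[(tert-butyldimethylsilyl)oxy]-5-{(2S)-2-methyl-3-oxo-5-[(2Z)-4-oxobut-2-en-2-yl]-2,3-dihydrofuran-2-yl}pent-2-enoate | O=C/C=C(/C)C1=CC(=O)[C@@](C)(O1)[C@H](O[Si](C)(C)C(C)(C)C)[C@@H](O[Si](C)(C)C(C)(C)C)/C=C(\CBr)C(=O)OC | intermediate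
17 | methyl (4Z,6R,7S,8S,9R,10S)-8,9-bis[(tert-butyldimethylsilyl)oxy]-3,10-epoxy-6-hydroxy-1-oxogermacra-2,4,11(13)-trien-12-oate (seco hydroxy ester) | CC(C)(C)[Si](C)(C)O[C@H]1[C@H]([C@H](O)/C=C(/C)C2=CC(=O)[C@@](C)(O2)[C@@H]1O[Si](C)(C)C(C)(C)C)C(=C)C(=O)OC | intermediate
18 | (4Z,6R,7S,8S,9R,10S)-8,9-bis[(tert-butyldimethylsilyl)oxy]-3,10-epoxy-1-oxogermacra-2,4,11(13)-trien-12,6-olide (trans-fused lactone) | CC(C)(C)[Si](C)(C)O[C@H]1[C@@H]2[C@@H](/C=C(/C)C3=CC(=O)[C@@](C)(O3)[C@@H]1O[Si](C)(C)C(C)(C)C)OC(=O)C2=C | intermediate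
19 | (4Z,6R,7R,8S,9R,10S)-3,10-epoxy-8,9-dihydroxy-1-oxogermacra-2,4,11(13)-trien-12,6-olide | O[C@H]1[C@@H]2[C@@H](/C=C(/C)C3=CC(=O)[C@@](C)(O3)[C@@H]1O)OC(=O)C2=C | intermediate
20 | magnesium 8,9-diolate of 19 (O8,O9-bound magnesium alkoxide) | [Mg+2].[O-][C@H]1[C@@H]2[C@@H](/C=C(/C)C3=CC(=O)[C@@](C)(O3)[C@@H]1[O-])OC(=O)C2=C | intermediate
21 | (4Z,6R,7R,8S,9R,10S,11S)-3,10:11,13-diepoxy-8,9-dihydroxy-1-oxogermacra-2,4-dien-12,6-olide | O[C@H]1[C@@H]2[C@@H](/C=C(/C)C3=CC(=O)[C@@](C)(O3)[C@@H]1O)OC(=O)[C@@]21CO1 | intermediate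
22 | methacryloyl chloride (2-methylprop-2-enoyl chloride) | C=C(C)C(Cl)=O | starting material
23 | (4Z,6R,7S,8S,9R,10S,11S)-3,10:11,13-diepoxy-9-hydroxy-8-(2-methylprop-2-enoyloxy)-1-oxogermacra-2,4-dien-12,6-olide (CNP0407138.2) | C=C(C)C(=O)O[C@H]1[C@@H]2[C@@H](/C=C(/C)C3=CC(=O)[C@@](C)(O3)[C@@H]1O)OC(=O)[C@@]21CO1 | target

## Step count and risks

Total step count: 11. Longest linear sequence: 10 steps (steps 2–11 from 3; equally step 1 then steps 3–11 from 1).

The three steps most likely to fail: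

Step 3 (double addition; configuration of carbinol C1, which later becomes C10). The Felkin–Anh preference could be eroded or reversed by the lithium alkoxides present. The fallback sets out from lactone 4 and comes back to the route at dialkoxide 9. The two carbon nucleophiles are introduced in the opposite order: lithium acetylide 8 is added to 4 at −78 °C and the mixture is quenched to isolate alkynyl lactol F1. F1 is then treated with an excess of 1-ethoxyvinyllithium 6 (−78 → −20 °C), which opens the lactol and adds to the ynone. Because the directing centre C9 is the same while the roles of the two groups are exchanged, the prevailing facial bias now gives the opposite C1 configuration, which corrects a main-order result that favoured the C1 epimer. Silylation and hydrolysis then follow as before through 10 to 11.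

Step 8 (macrocyclisation; ring closure, trans-lactone and C7/C8 relationship). Oligomerisation or a cis-lactone/C7-epimer is possible, because acyclic 2-(alkoxycarbonyl)allyl metals often favour syn adducts. The fallback sets out from bromide 16 and comes back at macrolactone 18. Palladium-catalysed borylation of the allylic bromide (B2pin2, Pd2(dba)3) gives allylboronate aldehyde F2, in which the nucleophile is a configurationally defined allylboronate that does not add to the aldehyde at room temperature. Brønsted-acid catalysis (TfOH, toluene, high dilution) then triggers the intramolecular allylboration and lactonisation. This acid-catalysed variant is known for 2-alkoxycarbonyl allylboronates to deliver trans-β,γ-disubstituted α-methylene lactones.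

Step 10 (the proposed magnesium-templated epoxidation). It is new; translactonisation to the 8,12-olide, oxa-Michael addition, or closure on the wrong face may compete. The fallback uses known chemistry, sets out from diol 19 and comes back at epoxide 21. Hydroxyl-directed osmylation (OsO4·TMEDA, CH2Cl2, −78 °C; NaHSO3 work-up) is delivered by hydrogen bonding from the C8/C9 hydroxyls to the face of the exocyclic alkene syn to C8 and gives tetraol F3. Selective sulfonylation of its primary C13 hydroxyl (TsCl, Et3N, Bu2SnO cat.) gives tosylate F4. K2CO3 in acetone then closes the epoxide by attack of the tertiary C11 alkoxide on C13, which leaves C11 (S) untouched.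

## Further compounds

F1 | step 3 | (3R,4S)-3,4-bis[(tert-butyldimethylsilyl)oxy]-2-[(3Z)-3-methyl-5-(triethylsilyloxy)pent-3-en-1-yn-1-yl]oxolan-2-ol (alkynyl lactol, C2 epimers) | OC1(C#C/C(C)=C\CO[Si](CC)(CC)CC)[C@H](O[Si](C)(C)C(C)(C)C)[C@@H](O[Si](C)(C)C(C)(C)C)CO1
F2 | step 8 | allylboronate aldehyde: 16 with CH2Bpin in place of CH2Br, same double-bond geometry (formally 2E), 4S,5R | O=C/C=C(/C)C1=CC(=O)[C@@](C)(O1)[C@H](O[Si](C)(C)C(C)(C)C)[C@@H](O[Si](C)(C)C(C)(C)C)/C=C(\CB2OC(C)(C)C(C)(C)O2)C(=O)OC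
F3 | step 10 | (4Z,6R,7R,8S,9R,10S,11S)-3,10-epoxy-8,9,11,13-tetrahydroxy-1-oxogermacra-2,4-dien-12,6-olide (tetraol) | O[C@H]1[C@@H]2[C@@H](/C=C(/C)C3=CC(=O)[C@@](C)(O3)[C@@H]1O)OC(=O)[C@@]2(O)CO
F4 | step 10 | (4Z,6R,7R,8S,9R,10S,11S)-3,10-epoxy-8,9,11-trihydroxy-13-(4-methylbenzenesulfonyloxy)-1-oxogermacra-2,4-dien-12,6-olide (tosylate) | O[C@H]1[C@@H]2[C@@H](/C=C(/C)C3=CC(=O)[C@@](C)(O3)[C@@H]1O)OC(=O)[C@@]2(O)COS(=O)(=O)c1ccc(C)cc1
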